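**Strategy.** The ten-membered carbocycle is disconnected at C8–C9 (germacrane numbering) by an anionic oxy-Cope retron: the C6 oxygen, the C7–C8 unit and the C1=C10–C9 allyl unit map onto a trans-2-alkenyl-1-[(Z)-2-alkoxyvinyl]cyclohexanol. One operation forms C8–C9, expands the six-membered ring to the cyclodecenone, sets C8 through a chair transition state and, by alkylation of the nascent enolate, C7. The precursor is an isopulegol-like cyclohexanol whose single purchased stereocentre (C4, from (R)-cyclohex-3-ene-1-carboxylic acid) controls C1 and C6. The ring-trans C1=C10 alkene delivered by the chair is then equilibrated to the ring-cis isomer, and C6 follows by chelation-controlled reduction.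

Key step: step 10

Remark: germacrane labels are used throughout (ring C1–C10, lactone carbons C11–C13, C14 on C10, C15 on C4; the cyclohexane precursors carry the same labels C1–C6; α is the face of H-7), and both enantiomers of cyclohex-3-ene-1-carboxylic acid and 2-bromoprop-2-en-1-ol are taken to be commercial.

## Route

Step 1
Reactants: 1 2-bromoprop-2-en-1-ol
Product: 2 silyl ether of 2-bromoallyl alcohol
Conditions: TBSCl, imidazole, CH2Cl2, 0 °C → rt
Reagents that add atoms: tert-butyldimethylsilyl chloride, CC(C)(C)[Si](C)(C)Cl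
Why: Imidazole-promoted silylation of the primary allylic alcohol protects the future C14 hydroxyl; no stereocentre is involved.

Step 2
Reactants: 3 trichloroethylene; 4 (4-methoxyphenyl)methanol
Product: 6 (E)-1,2-dichlorovinyl 4-methoxybenzyl ether, via potassium alkoxide 5 (not isolated)
Conditions: KH, THF, 0 °C; then Cl2C=CHCl, −50 °C → rt
Reagents that add atoms: none
Why: Base-mediated vinylic substitution of the alkoxide on trichloroethylene should give the E-dichlorovinyl ether, the usual precursor of a lithium alkoxyacetylide.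

Step 3
Reactants: 7 (R)-cyclohex-3-ene-1-carboxylic acid
Product: 9 iodolactone, via sodium carboxylate 8 (not isolated)
Conditions: I2, KI, NaHCO3, H2O, rt, dark
Reagents that add atoms: iodine, [I][I]
Why: Iodolactonisation adds carboxylate and iodine anti across the alkene, so C4 places the C6 oxygen cis to C15 and the C1 iodide trans to that oxygen.

Step 4
Reactants: 9 iodolactone; 2 silyl ether of 2-bromoallyl alcohol
Product: 10 alkenyl lactone
Conditions: NiI2 (10 mol %), 4,4′-di-tert-butyl-2,2′-bipyridine (10 mol %), Mn powder, NaI, DMA, 25–40 °C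
Reagents that add atoms: none
Why: Nickel-catalysed reductive cross-electrophile coupling of a secondary alkyl iodide with an alkenyl bromide; the C1 radical should be captured on the exo face anti to the neighbouring C–O bond, so the alkenyl group takes the place of iodine, trans to C15.

Step 5
Reactants: 10 alkenyl lactone
Product: 11 diol
Conditions: LiAlH4, THF, 0 °C; aqueous NaOH work-up
Reagents that add atoms: none
Why: Hydride reduction of the lactone gives the primary C15 alcohol and the secondary C6 alcohol without touching C1, C4 or C6.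

Step 6
Reactants: 11 diol
Product: 12 secondary alcohol
Conditions: TBSCl (1.05 equiv), imidazole, CH2Cl2, −20 → 0 °C
Reagents that add atoms: tert-butyldimethylsilyl chloride, CC(C)(C)[Si](C)(C)Cl
Why: The primary hydroxyl should silylate much faster than the hindered secondary one flanked by the branched alkenyl group.

Step 7
Reactants: 12 secondary alcohol
Product: 13 ketone
Conditions: Dess–Martin periodinane, NaHCO3, CH2Cl2, 0 °C → rt
Reagents that add atoms: none
Why: Buffered Dess–Martin oxidation should give the β,γ-unsaturated ketone without moving the alkene into conjugation; the trans-2,5 arrangement is also the thermodynamic one.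

Step 8
Reactants: 13 ketone; 6 (E)-1,2-dichlorovinyl 4-methoxybenzyl ether
Product: 15 alkynyl carbinol, via lithium alkoxyacetylide 14 (not isolated)
Conditions: 6, n-BuLi (2.1 equiv), THF, −78 → −40 °C; CeCl3, −78 °C; then 13, −78 °C
Reagents that add atoms: none
Why: 1,2-Addition of the alkynylcerium reagent should occur by equatorial attack anti to the adjacent equatorial alkenyl group, as with other 2-branched cyclohexanones, which places the alkyne trans to that group and the hydroxyl axial, while cerium suppresses enolisation.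

Step 9
Reactants: 15 alkynyl carbinol
Product: 16 (Z)-enol ether carbinol
Conditions: H2 (1 atm), Pd/CaCO3 poisoned with Pb(OAc)2 (Lindlar catalyst), quinoline, EtOAc, rt
Reagents that add atoms: none
Why: Lindlar semi-hydrogenation adds hydrogen syn to the ynol ether and should give the Z enol ether, leaving the 1,1-disubstituted alkene and the benzyl-type ether intact.

Step 10
Reactants: 16 (Z)-enol ether carbinol
Product: 19 ring-trans keto ester, via potassium alkoxide 17 (not isolated), via potassium enolate 18 (not isolated)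
Conditions: KN(SiMe3)2 (1.1 equiv), 18-crown-6, THF, 0 °C → rt; then BrCH2CO2Me, −78 → −40 °C
Reagents that add atoms: methyl bromoacetate, COC(=O)CBr
Why: Deprotonation gives alkoxide 17, whose oxyanion-accelerated [3,3] sigmatropic shift (anionic oxy-Cope rearrangement) forms C8–C9 while C1–C6 breaks, so the cyclohexane grows into the ten-membered potassium enolate 18, which is alkylated at C7 in the same flask. The closest known reaction type is the anionic oxy-Cope ring expansion of trans-1,2-dialkenylcyclohexanols to cyclodec-5-enones with in situ C-alkylation of the regiodefined enolate. The ten-membered ring closes in a pericyclic suprafacial–suprafacial mode through a chair transition state fused to the cyclohexane chair that carries all three carbon substituents equatorial. C8 is set by this chair (both ring bonds pseudo-equatorial, the Z enol ether oxygen pseudo-axial), its sense relayed from C1 and C6 and hence from C4, and C7 is set by alkylation on the outer face of the enolate, the inner face being covered by C9 and the transannular C1=C10 unit. The step needs chair over boat (secured by the trans-diequatorial dialkenyl arrangement), C7 over C5 and carbon over oxygen alkylation (secured by the regiodefined enolate and the soft bromide), and alkylation ahead of β-elimination of the C8 alkoxide (addressed by cooling as soon as the shift is complete; the C8–O bond can lie in the enolate plane). The chair delivers the ring-trans C1=C10 geometry, which step 11 corrects.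

Step 11
Reactants: 19 ring-trans keto ester
Product: 20 ring-cis keto ester
Conditions: PhSSPh (0.2 equiv), hν (350 nm), benzene, rt
Reagents that add atoms: none
Why: Reversible addition of the phenylthiyl radical to the trisubstituted alkene should equilibrate it to the ring-cis isomer, the more stable geometry of a cyclodecene; no stereocentre is touched.

Step 12
Reactants: 20 ring-cis keto ester
Product: 22 trans-fused lactone, via hydroxy ester 21 (not isolated)
Conditions: SmI2 (3 equiv), MeOH, THF, 0 °C; then PPTS (cat.), CH2Cl2, rt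
Reagents that add atoms: none
Why: Samarium diiodide reduction of the β-alkoxy ketone through a chelate between the ketone and the C8 ether oxygen should give the 1,3-anti alcohol (6α-O), which closes on the methyl ester to the trans-fused γ-lactone while O8 stays blocked.

Step 13
Reactants: 22 trans-fused lactone
Product: 25 α-methylene lactone, via Mannich base 23 (not isolated), via ammonium iodide 24 (not isolated)
Conditions: LiN(SiMe3)2, THF, −78 °C; CH2=NMe2+ I−, −78 → 0 °C; MeI, MeOH, rt; NaHCO3 (aq), CH2Cl2
Reagents that add atoms: Eschenmoser's salt (N,N-dimethylmethyleneiminium iodide), C=[N+](C)C.[I-]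
Why: Eschenmoser methylenation: Mannich reaction of the lactone enolate at C11, quaternisation and elimination of trimethylamine install C13 without touching C7.

Step 14
Reactants: 25 α-methylene lactone
Product: 26 C8 alcohol
Conditions: DDQ, CH2Cl2/pH 7 buffer, 0 °C
Reagents that add atoms: none
Why: Oxidative cleavage of the 4-methoxybenzyl ether frees only the C8 hydroxyl; silyl ethers, both alkenes and the lactone should be inert.

Step 15
Reactants: 26 C8 alcohol
Product: 27 bis-silylated target
Conditions: angelic acid, 2,4,6-Cl3C6H2COCl, Et3N, toluene, rt; then 26, 75 °C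
Reagents that add atoms: angelic acid [(Z)-2-methylbut-2-enoic acid], C/C=C(/C)C(=O)O
Why: Yamaguchi esterification through the mixed anhydride without a nucleophilic amine catalyst should acylate the only free hydroxyl and keep the Z geometry of the angelate.

Step 16
Reactants: 27 bis-silylated target
Product: 28 CNP0262807.1
Conditions: HF·pyridine, pyridine, THF, 0 °C → rt
Reagents that add atoms: none
Why: Buffered fluoride desilylation removes both primary silyl ethers while the angelate and the α-methylene lactone survive.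

## Compound list

1 | 2-bromoprop-2-en-1-ol | C=C(Br)CO | starting material
2 | [(2-bromoprop-2-en-1-yl)oxy](tert-butyl)dimethylsilane | C=C(Br)CO[Si](C)(C)C(C)(C)C | intermediate
3 | trichloroethylene | ClC=C(Cl)Cl | starting material
4 | (4-methoxyphenyl)methanol | COc1ccc(CO)cc1 | starting material
5 | potassium (4-methoxyphenyl)methanolate (formed in the flask) | COc1ccc(C[O-])cc1.[K+] | intermediate
6 | 1-({[(E)-1,2-dichloroethenyl]oxy}methyl)-4-methoxybenzene | Cl/C=C(/Cl)OCc1ccc(OC)cc1 | intermediate
7 | (R)-cyclohex-3-ene-1-carboxylic acid | OC(=O)[C@H]1CC=CCC1 | starting material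
8 | sodium (R)-cyclohex-3-ene-1-carboxylate (formed in the flask) | [Na+].[O-]C(=O)[C@H]1CC=CCC1 | intermediate
9 | (1R,4R,5R)-4-iodo-6-oxabicyclo[3.2.1]octan-7-one | O=C1O[C@@H]2C[C@H]1CC[C@H]2I | intermediate
10 | (1R,4S,5R)-4-{3-[(tert-butyldimethylsilyl)oxy]prop-1-en-2-yl}-6-oxabicyclo[3.2.1]octan-7-one | O=C1O[C@@H]2C[C@H]1CC[C@H]2C(=C)CO[Si](C)(C)C(C)(C)C | intermediate
11 | (1R,2S,5R)-2-{3-[(tert-butyldimethylsilyl)oxy]prop-1-en-2-yl}-5-(hydroxymethyl)cyclohexan-1-ol (all substituents equatorial) | OC[C@@H]1CC[C@@H](C(=C)CO[Si](C)(C)C(C)(C)C)[C@H](O)C1 | intermediate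
12 | (1R,2S,5R)-2-{3-[(tert-butyldimethylsilyl)oxy]prop-1-en-2-yl}-5-{[(tert-butyldimethylsilyl)oxy]methyl}cyclohexan-1-ol | CC(C)(C)[Si](C)(C)OC[C@@H]1CC[C@@H](C(=C)CO[Si](C)(C)C(C)(C)C)[C@H](O)C1 | intermediate
13 | (2S,5R)-2-{3-[(tert-butyldimethylsilyl)oxy]prop-1-en-2-yl}-5-{[(tert-butyldimethylsilyl)oxy]methyl}cyclohexan-1-one (2,5-trans) | CC(C)(C)[Si](C)(C)OC[C@@H]1CC[C@@H](C(=C)CO[Si](C)(C)C(C)(C)C)C(=O)C1 | intermediate
14 | lithium 2-[(4-methoxybenzyl)oxy]ethynide (formed in the flask) | [Li+].[C-]#COCc1ccc(OC)cc1 | intermediate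
15 | (1S,2S,5R)-2-{3-[(tert-butyldimethylsilyl)oxy]prop-1-en-2-yl}-5-{[(tert-butyldimethylsilyl)oxy]methyl}-1-{[(4-methoxybenzyl)oxy]ethynyl}cyclohexan-1-ol (alkyne trans to the C2 alkenyl group, hydroxyl axial) | CC(C)(C)[Si](C)(C)OC[C@@H]1CC[C@@H](C(=C)CO[Si](C)(C)C(C)(C)C)[C@](O)(C#COCc2ccc(OC)cc2)C1 | intermediate
16 | (1S,2S,5R)-2-{3-[(tert-butyldimethylsilyl)oxy]prop-1-en-2-yl}-5-{[(tert-butyldimethylsilyl)oxy]methyl}-1-{(Z)-2-[(4-methoxybenzyl)oxy]ethenyl}cyclohexan-1-ol | CC(C)(C)[Si](C)(C)OC[C@@H]1CC[C@@H](C(=C)CO[Si](C)(C)C(C)(C)C)[C@](O)(/C=C\OCc2ccc(OC)cc2)C1 | intermediate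
17 | potassium alkoxide of 16 (formed in the flask) | CC(C)(C)[Si](C)(C)OC[C@@H]1CC[C@@H](C(=C)CO[Si](C)(C)C(C)(C)C)[C@]([O-])(/C=C\OCc2ccc(OC)cc2)C1.[K+] | intermediate
18 | potassium enolate of the ring-trans cyclodecenone (formed in the flask; O− on C6, C6=C7 with C5 and C8 trans, ring-trans C1=C10, 8β-(4-methoxybenzyloxy), 4α-silyloxymethyl) | [K+].[O-]/C1=C\[C@H](OCc2ccc(OC)cc2)C/C(CO[Si](C)(C)C(C)(C)C)=C/CC[C@@H](CO[Si](C)(C)C(C)(C)C)C1 | intermediate
19 | methyl 2-[(4R,7R,8R)-14,15-bis(tert-butyldimethylsilyloxy)-8-(4-methoxybenzyloxy)-6-oxogermacr-1(10)-en-7-yl]acetate, ring-trans C1=C10 (C2 and C9 trans), H-7α, H-8α | O=C1[C@H](CC(=O)OC)[C@H](OCc2ccc(OC)cc2)C/C(CO[Si](C)(C)C(C)(C)C)=C/CC[C@@H](CO[Si](C)(C)C(C)(C)C)C1 | intermediate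
20 | same keto ester as 19 with ring-cis C1=C10 (C2 and C9 cis) | O=C1[C@H](CC(=O)OC)[C@H](OCc2ccc(OC)cc2)C/C(CO[Si](C)(C)C(C)(C)C)=C\CC[C@@H](CO[Si](C)(C)C(C)(C)C)C1 | intermediate
21 | methyl 2-[(4R,6R,7S,8R)-14,15-bis(tert-butyldimethylsilyloxy)-6-hydroxy-8-(4-methoxybenzyloxy)germacr-1(10)-en-7-yl]acetate, ring-cis, 6α-OH (formed in the flask) | O[C@H]1[C@H](CC(=O)OC)[C@H](OCc2ccc(OC)cc2)C/C(CO[Si](C)(C)C(C)(C)C)=C\CC[C@@H](CO[Si](C)(C)C(C)(C)C)C1 | intermediate
22 | (4R,6R,7R,8R)-14,15-bis(tert-butyldimethylsilyloxy)-8-(4-methoxybenzyloxy)germacr-1(10)-en-6α,12-olide, ring-cis, 8β-O, trans-fused lactone | O=C1O[C@@H]2C[C@H](CO[Si](C)(C)C(C)(C)C)CC/C=C(/CO[Si](C)(C)C(C)(C)C)C[C@@H](OCc3ccc(OC)cc3)[C@H]2C1 | intermediate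
23 | 11-(dimethylaminomethyl) derivative of 22 (C11 epimers; formed in the flask) | CN(C)CC1C(=O)O[C@@H]2C[C@H](CO[Si](C)(C)C(C)(C)C)CC/C=C(/CO[Si](C)(C)C(C)(C)C)C[C@@H](OCc3ccc(OC)cc3)[C@@H]12 | intermediate
24 | trimethylammonium iodide of 23 (formed in the flask) | C[N+](C)(C)CC1C(=O)O[C@@H]2C[C@H](CO[Si](C)(C)C(C)(C)C)CC/C=C(/CO[Si](C)(C)C(C)(C)C)C[C@@H](OCc3ccc(OC)cc3)[C@@H]12.[I-] | intermediate
25 | (4R,6R,7R,8R)-14,15-bis(tert-butyldimethylsilyloxy)-8-(4-methoxybenzyloxy)germacra-1(10),11(13)-dien-6α,12-olide, ring-cis | C=C1C(=O)O[C@@H]2C[C@H](CO[Si](C)(C)C(C)(C)C)CC/C=C(/CO[Si](C)(C)C(C)(C)C)C[C@@H](OCc3ccc(OC)cc3)[C@@H]12 | intermediate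
26 | (4R,6R,7R,8R)-14,15-bis(tert-butyldimethylsilyloxy)-8β-hydroxygermacra-1(10),11(13)-dien-6α,12-olide, ring-cis | C=C1C(=O)O[C@@H]2C[C@H](CO[Si](C)(C)C(C)(C)C)CC/C=C(/CO[Si](C)(C)C(C)(C)C)C[C@@H](O)[C@@H]12 | intermediate
27 | (4R,6R,7S,8R)-8β-angeloyloxy-14,15-bis(tert-butyldimethylsilyloxy)germacra-1(10),11(13)-dien-6α,12-olide, ring-cis | C=C1C(=O)O[C@@H]2C[C@H](CO[Si](C)(C)C(C)(C)C)CC/C=C(/CO[Si](C)(C)C(C)(C)C)C[C@@H](OC(=O)/C(C)=C\C)[C@@H]12 | intermediate
28 | CNP0262807.1, (4R,6R,7S,8R)-8β-angeloyloxy-14,15-dihydroxygermacra-1(10),11(13)-dien-6α,12-olide, ring-cis C1=C10, 4α-hydroxymethyl | C=C1C(=O)O[C@@H]2C[C@H](CO)CC/C=C(/CO)C[C@@H](OC(=O)/C(C)=C\C)[C@@H]12 | target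

## Step count and risks

Total step count: 16. Longest linear sequence: 14 steps (steps 3 to 16, from acid 7).

Steps most likely to fail:

Step 10. The potassium enolate 18 carries the C8 ether oxygen in the β-position, so during the time the rearrangement needs at room temperature the alkoxide may be expelled (β-elimination to a cyclodecadienone); alkylation at oxygen or on the inner face is a lesser risk. The fallback avoids any enolate at room temperature: carbinol 16 is rearranged under neutral conditions by the palladium-catalysed oxy-Cope reaction (PdCl2(PhCN)2, 10 mol %, THF, rt), which should pass through the same chair-type array and give the ring-trans β-alkoxy cyclodecenone F1 with the same C8 configuration. The lithium enolate of F1 is then formed at −78 °C (LiN(SiMe3)2, THF), where β-alkoxy lithium enolates do not eliminate, and alkylated with methyl bromoacetate to come back to 19; the price is that enolisation toward C7 and not C5 is no longer guaranteed.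

Step 4. The alkyl iodide may be reduced with loss of the neighbouring carboxylate (re-opening to the cyclohexenecarboxylate), or the hindered alkenylnickel species may capture the radical slowly. The fallback sets out from 9 and builds the same ketone by enone chemistry. Elimination with DBU gives the unsaturated lactone F2; LiAlH4 gives the allylic diol F3; TBSCl/imidazole silylates the primary hydroxyl to F4; MnO2 gives the enone F5; I2/pyridine gives the 2-iodoenone F6. The alkenylstannane F7 is made from 2 (t-BuLi, then Bu3SnCl) and joined to F6 by Stille coupling (Pd2(dba)3, AsPh3, CuI) to give the cross-conjugated dienone F8. Conjugate reduction with LiBH(s-Bu)3 at −78 °C and kinetic protonation at C1 should then give the trans ketone and come back to the route at 13.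

Step 11. The radical equilibration may stall or end in a mixture if the ring-cis preference is smaller than in the parent cyclodecene. The fallback makes the isomerisation strongly downhill through the C14 aldehyde. Keto ester 19 is taken without isomerisation through the conditions of step 12 to the ring-trans lactone F9; HF·pyridine gives the diol F10; MnO2 oxidises only the allylic C14 alcohol to the ring-trans enal F11. This 2-substituted enal should equilibrate (catalytic I2 or DABCO, CH2Cl2) to the ring-cis enal F12, favoured both as the trans-enal and as the cis-cycloalkene. Luche reduction (NaBH4, CeCl3, MeOH) gives the ring-cis diol F13, and TBSCl/imidazole brings the material back to 22.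

Further compounds
F1 | step 10 | (4R,8R)-14,15-bis(tert-butyldimethylsilyloxy)-8-(4-methoxybenzyloxy)germacr-1(10)-en-6-one, ring-trans | O=C1C[C@H](OCc2ccc(OC)cc2)C/C(CO[Si](C)(C)C(C)(C)C)=C/CC[C@@H](CO[Si](C)(C)C(C)(C)C)C1
F2 | step 4 | (1R,5R)-6-oxabicyclo[3.2.1]oct-3-en-7-one | O=C1O[C@@H]2C[C@H]1CC=C2
F3 | step 4 | (1R,5R)-5-(hydroxymethyl)cyclohex-2-en-1-ol | OC[C@@H]1CC=C[C@H](O)C1
F4 | step 4 | (1R,5R)-5-{[(tert-butyldimethylsilyl)oxy]methyl}cyclohex-2-en-1-ol | CC(C)(C)[Si](C)(C)OC[C@@H]1CC=C[C@H](O)C1
F5 | step 4 | (R)-5-{[(tert-butyldimethylsilyl)oxy]methyl}cyclohex-2-en-1-one | CC(C)(C)[Si](C)(C)OC[C@@H]1CC=CC(=O)C1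
F6 | step 4 | (R)-5-{[(tert-butyldimethylsilyl)oxy]methyl}-2-iodocyclohex-2-en-1-one | CC(C)(C)[Si](C)(C)OC[C@@H]1CC=C(I)C(=O)C1
F7 | step 4 | tributyl{3-[(tert-butyldimethylsilyl)oxy]prop-1-en-2-yl}stannane | CCCC[Sn](CCCC)(CCCC)C(=C)CO[Si](C)(C)C(C)(C)C
F8 | step 4 | (R)-2-{3-[(tert-butyldimethylsilyl)oxy]prop-1-en-2-yl}-5-{[(tert-butyldimethylsilyl)oxy]methyl}cyclohex-2-en-1-one | CC(C)(C)[Si](C)(C)OC[C@@H]1CC=C(C(=C)CO[Si](C)(C)C(C)(C)C)C(=O)C1
F9 | step 11 | ring-trans isomer of lactone 22 | O=C1O[C@@H]2C[C@H](CO[Si](C)(C)C(C)(C)C)CC/C=C(\CO[Si](C)(C)C(C)(C)C)C[C@@H](OCc3ccc(OC)cc3)[C@H]2C1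
F10 | step 11 | ring-trans 14,15-diol of F9 | O=C1O[C@@H]2C[C@H](CO)CC/C=C(\CO)C[C@@H](OCc3ccc(OC)cc3)[C@H]2C1
F11 | step 11 | ring-trans 14-aldehyde (formyl cis to C2) | O=C1O[C@@H]2C[C@H](CO)CC/C=C(\C=O)C[C@@H](OCc3ccc(OC)cc3)[C@H]2C1
F12 | step 11 | ring-cis 14-aldehyde (formyl trans to C2) | O=C1O[C@@H]2C[C@H](CO)CC/C=C(/C=O)C[C@@H](OCc3ccc(OC)cc3)[C@H]2C1
F13 | step 11 | ring-cis 14,15-diol | O=C1O[C@@H]2C[C@H](CO)CC/C=C(/CO)C[C@@H](OCc3ccc(OC)cc3)[C@H]2C1
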